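**Plan**
- Cuts, in order: both isovalerate C–O bonds; the C≡C–CH2 bond of the butynyl chain (acetylide plus oxirane); the outer alkyne carbon (dibromomethylenation of an aldehyde). The inner alkyne carbon is then an ester carbon on C5 of ring A.
- Enabling feature: in ring A (the thiophene carrying the butynyl chain) S1 lies between C2, bonded to ring B, and C5, bonded to an exocyclic carbon, while C3 and C4 are plain CH. The C4–C5 bond is therefore the retron of an aldol condensation of an S–CH2–CO2Me carbon onto the CHO of a β-sulfanyl enal.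
- Further cuts: S1–C2 (thioglycolate on a β-chloroenal) and C3–C4 (formyl carbon from DMF). C2 and C3 come from an acetyl group on C5 of ring B.
- Forward: ring B is bought as thiophen-2-ylmethanol, silylated, acetylated, chloroformylated and sulfanylated. Ring A then closes at carbon, the chain grows from the ester (aldehyde, dibromoalkene, acetylide, oxirane), and desilylation and double acylation finish the route.
- Stereochemistry: the target has no stereocentre and no stereogenic alkene. Only the Z geometry of the chloro- and sulfanyl-enals matters; the chloroformylation sets it, the substitution keeps it, and aromatisation erases it.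

Key step: step 5

Remark: the iminium salt formed in step 3 is drawn as its chloride, and oxirane is taken as its commercial solution in THF.

**Step 1**
Reactants: 1 thiophen-2-ylmethanol; 2 tert-butyl(chloro)diphenylsilane
Product: 3 tert-butyl(diphenyl)(thiophen-2-ylmethoxy)silane
Conditions: TBDPSCl, imidazole, CH2Cl2, 0 °C → rt
Reagents that add atoms: tert-butyl(chloro)diphenylsilane 2, CC(C)(C)[Si](Cl)(c1ccccc1)c1ccccc1
Why: Imidazole-promoted O-silylation of a primary alcohol, with the hindered tert-butyldiphenylsilyl ether chosen because it best tolerates the chloroiminium medium, the organolithiums and the aluminium hydride used later.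

**Step 2**
Reactants: 3 tert-butyl(diphenyl)(thiophen-2-ylmethoxy)silane; 4 N-methoxy-N-methylacetamide
Product: 7 1-(5-{[(tert-butyldiphenylsilyl)oxy]methyl}thiophen-2-yl)ethan-1-one, via 5-lithiothiophene 5 (not isolated), via lithium hemiaminal adduct 6 (not isolated)
Conditions: n-BuLi, THF, −78 → −20 °C; then MeC(O)N(OMe)Me, −78 → 0 °C; then aq NH4Cl
Reagents that add atoms: N-methoxy-N-methylacetamide 4, CON(C)C(C)=O
Why: α-Lithiation at the only free α-position of the thiophene followed by a Weinreb ketone synthesis, in which chelated adduct 6 prevents over-addition and no Friedel–Crafts Lewis acid is present to ionise the thenylic silyl ether.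

**Step 3**
Reactants: 7 1-(5-{[(tert-butyldiphenylsilyl)oxy]methyl}thiophen-2-yl)ethan-1-one; 8 N,N-dimethylformamide; 9 phosphoryl chloride
Product: 11 (Z)-3-(5-{[(tert-butyldiphenylsilyl)oxy]methyl}thiophen-2-yl)-3-chloroprop-2-enal, via chlorovinyl iminium chloride 10 (not isolated)
Conditions: POCl3, DMF, 0 → 55 °C; then aq NaOAc, 0 °C
Reagents that add atoms: N,N-dimethylformamide 8, CN(C)C=O; phosphoryl chloride 9, O=P(Cl)(Cl)Cl; water, O
Why: Vilsmeier–Haack–Arnold chloroformylation, in which the enol of ketone 7 is formylated by the chloroiminium salt from 8 and 9, the vinylogous amide oxygen is exchanged for chloride to give 10, and buffered hydrolysis should release mainly the Z enal (chlorine cis to formyl, thienyl trans), while the two occupied α-positions and the acyl group keep ring B from being formylated and disfavour ionisation of the thenylic silyl ether.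

**Step 4**
Reactants: 11 (Z)-3-(5-{[(tert-butyldiphenylsilyl)oxy]methyl}thiophen-2-yl)-3-chloroprop-2-enal; 12 methyl thioglycolate
Product: 13 methyl 2-{[(Z)-1-(5-{[(tert-butyldiphenylsilyl)oxy]methyl}thiophen-2-yl)-3-oxoprop-1-en-1-yl]sulfanyl}acetate
Conditions: HSCH2CO2Me (1.05 equiv), Et3N (1.1 equiv), CH2Cl2, −10 → 0 °C
Reagents that add atoms: methyl thioglycolate 12, COC(=O)CS
Why: Nucleophilic vinylic substitution by addition–elimination of the soft thiolate at the β-carbon, expected to retain the alkene geometry, with cold Et3N enolising the new S–CH2 ester too slowly to stop the open-chain sulfide from being isolated.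

**Step 5**
Reactants: 13 methyl 2-{[(Z)-1-(5-{[(tert-butyldiphenylsilyl)oxy]methyl}thiophen-2-yl)-3-oxoprop-1-en-1-yl]sulfanyl}acetate
Product: 15 methyl 5'-{[(tert-butyldiphenylsilyl)oxy]methyl}-[2,2'-bithiophene]-5-carboxylate, via dihydrothiophene aldol 14 (not isolated)
Conditions: DBU (1.1 equiv), THF, 0 °C → rt
Reagents that add atoms: none
Why: DBU removes a proton from the S–CH2–CO2Me methylene of 13, the most acidic C–H in the molecule because it lies between the ester and a sulfur whose lone pair is drawn into the enal, and the enolate carbon adds to the formyl carbon to make the C4–C5 bond of ring A and the aldolate of 14. The remaining C5–H of 14 is still α to the ester, so E1cB loss of hydroxide follows and is irreversible because it delivers the aromatic thiophene of 15. The closest known reaction type is the closing aldol–dehydration stage of the Fiesselmann thiophene synthesis from β-chlorovinyl aldehydes and thioglycolates, run here as an operation of its own. Ring A closes in the 5-(enolexo)-exo-trig mode, the five ring atoms being S1, C2, C3, C4 and C5 with the carbonyl oxygen left outside the ring. No stereocentre is created in 15, since the two transient centres of 14 vanish on dehydration. The step needs sulfur and formyl cis on the alkene and intramolecular aldol addition in preference to intermolecular condensation: the Z geometry of 13 holds the two reacting carbons within bonding distance, and the push–pull character of the β-sulfanyl enal lets any E isomer rotate or undergo reversible conjugate addition under the basic conditions and drain into the irreversible aromatisation.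

**Step 6**
Reactants: 15 methyl 5'-{[(tert-butyldiphenylsilyl)oxy]methyl}-[2,2'-bithiophene]-5-carboxylate
Product: 16 (5'-{[(tert-butyldiphenylsilyl)oxy]methyl}-[2,2'-bithiophen]-5-yl)methanol
Conditions: i-Bu2AlH (2.5 equiv), CH2Cl2, −78 → 0 °C; then aq potassium sodium tartrate
Reagents that add atoms: none
Why: Aluminium hydride reduction of a heteroaromatic ester to the primary alcohol, which leaves the silyl ether and both thiophenes untouched.

**Step 7**
Reactants: 16 (5'-{[(tert-butyldiphenylsilyl)oxy]methyl}-[2,2'-bithiophen]-5-yl)methanol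
Product: 17 5'-{[(tert-butyldiphenylsilyl)oxy]methyl}-[2,2'-bithiophene]-5-carbaldehyde
Conditions: MnO2 (activated, excess), CH2Cl2, rt
Reagents that add atoms: none
Why: Heterogeneous MnO2 oxidation of an activated thenylic (benzylic-type) alcohol, which stops at the aldehyde under neutral conditions.

**Step 8**
Reactants: 17 5'-{[(tert-butyldiphenylsilyl)oxy]methyl}-[2,2'-bithiophene]-5-carbaldehyde; 18 tetrabromomethane
Product: 19 tert-butyl{[5'-(2,2-dibromoethenyl)-[2,2'-bithiophen]-5-yl]methoxy}diphenylsilane
Conditions: CBr4, PPh3, CH2Cl2, 0 °C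
Reagents that add atoms: tetrabromomethane 18, BrC(Br)(Br)Br
Why: Ramirez dibromoolefination (first stage of the Corey–Fuchs homologation), a Wittig-type reaction of the ylide made in the flask with a non-enolisable aromatic aldehyde.

**Step 9**
Reactants: 19 tert-butyl{[5'-(2,2-dibromoethenyl)-[2,2'-bithiophen]-5-yl]methoxy}diphenylsilane; 20 oxirane
Product: 22 4-(5'-{[(tert-butyldiphenylsilyl)oxy]methyl}-[2,2'-bithiophen]-5-yl)but-3-yn-1-ol, via lithium acetylide 21 (not isolated)
Conditions: n-BuLi (2.1 equiv), THF, −78 → 0 °C; then BF3·OEt2, oxirane (THF solution), −78 °C; then H2O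
Reagents that add atoms: oxirane 20, C1CO1
Why: The second stage of the Corey–Fuchs sequence (Br/Li exchange, Fritsch–Buttenberg–Wiechell-type 1,2-hydrogen shift, deprotonation) gives acetylide 21, which opens BF3-activated oxirane by SN2 attack (Yamaguchi–Hirao alkynylation) at a temperature where the 1-bromobutane present does not alkylate it.

**Step 10**
Reactants: 22 4-(5'-{[(tert-butyldiphenylsilyl)oxy]methyl}-[2,2'-bithiophen]-5-yl)but-3-yn-1-ol
Product: 23 4-[5'-(hydroxymethyl)-[2,2'-bithiophen]-5-yl]but-3-yn-1-ol
Conditions: Bu4NF, THF, 0 °C → rt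
Reagents that add atoms: none
Why: Fluoride-induced desilylation driven by the strong Si–F bond, run under non-acidic conditions that spare the ionisable thenylic alcohol and the internal alkyne.

**Step 11**
Reactants: 23 4-[5'-(hydroxymethyl)-[2,2'-bithiophen]-5-yl]but-3-yn-1-ol; 24 isovaleryl chloride (3-methylbutanoyl chloride)
Product: 25 4-(5'-{[(3-methylbutanoyl)oxy]methyl}-[2,2'-bithiophen]-5-yl)but-3-yn-1-yl 3-methylbutanoate (target)
Conditions: i-BuCOCl (2.5 equiv), Et3N, DMAP (cat.), CH2Cl2, 0 °C → rt
Reagents that add atoms: isovaleryl chloride 24, CC(C)CC(=O)Cl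
Why: DMAP-catalysed acylation (nucleophilic catalysis) esterifies both primary alcohols in one operation, and since the two acyl groups are identical the hydroxyls need not be told apart.

**Compound list**
1 | thiophen-2-ylmethanol | OCc1cccs1 | starting material
2 | tert-butyl(chloro)diphenylsilane | CC(C)(C)[Si](Cl)(c1ccccc1)c1ccccc1 | starting material
3 | tert-butyl(diphenyl)(thiophen-2-ylmethoxy)silane | CC(C)(C)[Si](OCc1cccs1)(c1ccccc1)c1ccccc1 | intermediate
4 | N-methoxy-N-methylacetamide | CON(C)C(C)=O | starting material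
5 | (5-{[(tert-butyldiphenylsilyl)oxy]methyl}thiophen-2-yl)lithium | [Li]c1ccc(CO[Si](c2ccccc2)(c2ccccc2)C(C)(C)C)s1 | intermediate
6 | lithium 1-(5-{[(tert-butyldiphenylsilyl)oxy]methyl}thiophen-2-yl)-1-[methoxy(methyl)amino]ethan-1-olate (racemic) | [Li+].CC([O-])(N(C)OC)c1ccc(CO[Si](c2ccccc2)(c2ccccc2)C(C)(C)C)s1 | intermediate
7 | 1-(5-{[(tert-butyldiphenylsilyl)oxy]methyl}thiophen-2-yl)ethan-1-one | CC(=O)c1ccc(CO[Si](c2ccccc2)(c2ccccc2)C(C)(C)C)s1 | intermediate
8 | N,N-dimethylformamide | CN(C)C=O | starting material
9 | phosphoryl chloride | O=P(Cl)(Cl)Cl | starting material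
10 | (Z)-N-[3-chloro-3-(5-{[(tert-butyldiphenylsilyl)oxy]methyl}thiophen-2-yl)prop-2-en-1-ylidene]-N-methylmethanaminium chloride | Cl/C(c1ccc(CO[Si](c2ccccc2)(c2ccccc2)C(C)(C)C)s1)=C\C=[N+](C)C.[Cl-] | intermediate
11 | (Z)-3-(5-{[(tert-butyldiphenylsilyl)oxy]methyl}thiophen-2-yl)-3-chloroprop-2-enal | Cl/C(c1ccc(CO[Si](c2ccccc2)(c2ccccc2)C(C)(C)C)s1)=C\C=O | intermediate
12 | methyl thioglycolate | COC(=O)CS | starting material
13 | methyl 2-{[(Z)-1-(5-{[(tert-butyldiphenylsilyl)oxy]methyl}thiophen-2-yl)-3-oxoprop-1-en-1-yl]sulfanyl}acetate | COC(=O)CS/C(c1ccc(CO[Si](c2ccccc2)(c2ccccc2)C(C)(C)C)s1)=C\C=O | intermediate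
14 | methyl 5-(5-{[(tert-butyldiphenylsilyl)oxy]methyl}thiophen-2-yl)-3-hydroxy-2,3-dihydrothiophene-2-carboxylate (racemic diastereomer mixture) | COC(=O)C1SC(c2ccc(CO[Si](c3ccccc3)(c3ccccc3)C(C)(C)C)s2)=CC1O | intermediate
15 | methyl 5'-{[(tert-butyldiphenylsilyl)oxy]methyl}-[2,2'-bithiophene]-5-carboxylate | COC(=O)c1ccc(-c2ccc(CO[Si](c3ccccc3)(c3ccccc3)C(C)(C)C)s2)s1 | intermediate
16 | (5'-{[(tert-butyldiphenylsilyl)oxy]methyl}-[2,2'-bithiophen]-5-yl)methanol | OCc1ccc(-c2ccc(CO[Si](c3ccccc3)(c3ccccc3)C(C)(C)C)s2)s1 | intermediate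
17 | 5'-{[(tert-butyldiphenylsilyl)oxy]methyl}-[2,2'-bithiophene]-5-carbaldehyde | O=Cc1ccc(-c2ccc(CO[Si](c3ccccc3)(c3ccccc3)C(C)(C)C)s2)s1 | intermediate
18 | tetrabromomethane | BrC(Br)(Br)Br | starting material
19 | tert-butyl{[5'-(2,2-dibromoethenyl)-[2,2'-bithiophen]-5-yl]methoxy}diphenylsilane | BrC(Br)=Cc1ccc(-c2ccc(CO[Si](c3ccccc3)(c3ccccc3)C(C)(C)C)s2)s1 | intermediate
20 | oxirane | C1CO1 | starting material
21 | [(5'-{[(tert-butyldiphenylsilyl)oxy]methyl}-[2,2'-bithiophen]-5-yl)ethynyl]lithium | [Li]C#Cc1ccc(-c2ccc(CO[Si](c3ccccc3)(c3ccccc3)C(C)(C)C)s2)s1 | intermediate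
22 | 4-(5'-{[(tert-butyldiphenylsilyl)oxy]methyl}-[2,2'-bithiophen]-5-yl)but-3-yn-1-ol | OCCC#Cc1ccc(-c2ccc(CO[Si](c3ccccc3)(c3ccccc3)C(C)(C)C)s2)s1 | intermediate
23 | 4-[5'-(hydroxymethyl)-[2,2'-bithiophen]-5-yl]but-3-yn-1-ol | OCCC#Cc1ccc(-c2ccc(CO)s2)s1 | intermediate
24 | isovaleryl chloride (3-methylbutanoyl chloride) | CC(C)CC(=O)Cl | starting material
25 | 4-(5'-{[(3-methylbutanoyl)oxy]methyl}-[2,2'-bithiophen]-5-yl)but-3-yn-1-yl 3-methylbutanoate | CC(C)CC(=O)OCCC#Cc1ccc(-c2ccc(COC(=O)CC(C)C)s2)s1 | target

**Step count**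
Total steps: 11. Longest linear sequence: 11 steps, from 1 to 25.

**Steps most likely to fail**

Step 3. The POCl3/DMF medium may exchange or strip the thenylic silyl ether faster than the ketone is chloroformylated, or it may give poor control of the alkene geometry.
- The fallback sets out from 3 and returns at 13. It avoids POCl3 by building the sulfanyl enal through conjugate addition of the thiol to an ynal.
- Lithiation of 3 (n-BuLi, THF, passing through 5) and quenching with I2 should give tert-butyl[(5-iodothiophen-2-yl)methoxy]diphenylsilane F1.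
- Sonogashira coupling with prop-2-yn-1-ol (PdCl2(PPh3)2, CuI, Et3N) should give 3-(5-{[(tert-butyldiphenylsilyl)oxy]methyl}thiophen-2-yl)prop-2-yn-1-ol F2.
- MnO2 in CH2Cl2 should oxidise this to 3-(5-{[(tert-butyldiphenylsilyl)oxy]methyl}thiophen-2-yl)prop-2-ynal F3.
- Base-catalysed thia-Michael addition of 12 (catalytic Et3N, CH2Cl2, −20 °C) proceeds by anti addition. This places sulfur cis to the formyl group and delivers 13.

Step 4. Ring closure may begin during the substitution, because an amine base is present when the acidic S–CH2 group appears, so the open-chain precursor may not be obtained cleanly. Reversible thiol addition to the aldehyde or a second conjugate addition may also consume material.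
- The fallback sets out from 11 and returns at 13. It reverses the order in which the two S–C bonds are made.
- One equivalent of Na2S in DMF at 0 °C should displace chloride to give sodium (Z)-1-(5-{[(tert-butyldiphenylsilyl)oxy]methyl}thiophen-2-yl)-3-oxoprop-1-ene-1-thiolate F4.
- SN2 alkylation of this thiolate with methyl bromoacetate at 0 °C consumes the only base in the flask as the S–CH2 bond forms. Compound 13 should therefore remain until DBU is added in step 5.

Step 9. The dibromoalkene may convert incompletely into the acetylide. Bromide or surplus butyllithium may open the activated oxirane, the oxirane may oligomerise, and BF3 may erode the silyl ether.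
- The fallback sets out from 15 and returns at 22. It replaces the C(sp)–C(sp3) bond formation by a C(sp2)–C(sp) cross-coupling that brings in the four-carbon chain intact.
- Saponification (LiOH, THF–H2O, then citric acid) should give 5'-{[(tert-butyldiphenylsilyl)oxy]methyl}-[2,2'-bithiophene]-5-carboxylic acid F5.
- Ipso-iododecarboxylation of this electron-rich heteroaromatic acid (I2, K3PO4, MeCN, 100 °C) should give tert-butyl[(5'-iodo-[2,2'-bithiophen]-5-yl)methoxy]diphenylsilane F6.
- Sonogashira coupling with but-3-yn-1-ol (PdCl2(PPh3)2, CuI, Et3N) should give 22.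

**Further compounds**
F1 | step 3 | tert-butyl[(5-iodothiophen-2-yl)methoxy]diphenylsilane | Ic1ccc(CO[Si](c2ccccc2)(c2ccccc2)C(C)(C)C)s1
F2 | step 3 | 3-(5-{[(tert-butyldiphenylsilyl)oxy]methyl}thiophen-2-yl)prop-2-yn-1-ol | OCC#Cc1ccc(CO[Si](c2ccccc2)(c2ccccc2)C(C)(C)C)s1
F3 | step 3 | 3-(5-{[(tert-butyldiphenylsilyl)oxy]methyl}thiophen-2-yl)prop-2-ynal | O=CC#Cc1ccc(CO[Si](c2ccccc2)(c2ccccc2)C(C)(C)C)s1
F4 | step 4 | sodium (Z)-1-(5-{[(tert-butyldiphenylsilyl)oxy]methyl}thiophen-2-yl)-3-oxoprop-1-ene-1-thiolate | [Na+].[S-]/C(c1ccc(CO[Si](c2ccccc2)(c2ccccc2)C(C)(C)C)s1)=C\C=O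
F5 | step 9 | 5'-{[(tert-butyldiphenylsilyl)oxy]methyl}-[2,2'-bithiophene]-5-carboxylic acid | OC(=O)c1ccc(-c2ccc(CO[Si](c3ccccc3)(c3ccccc3)C(C)(C)C)s2)s1
F6 | step 9 | tert-butyl[(5'-iodo-[2,2'-bithiophen]-5-yl)methoxy]diphenylsilane | Ic1ccc(-c2ccc(CO[Si](c3ccccc3)(c3ccccc3)C(C)(C)C)s2)s1
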